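## The problem

Target **28** is a trans-fused hexahydroinden-2-one: a cyclopentanone (C1, C2, C3, C3a, C7a) shares the C3a–C7a bond with a cyclohexene (C4, C5, C6=C7). This numbering is used for every precursor as well. Four of the six stereocentres lie on the five-membered ring in an all-trans array; C1 and C3 flank the ketone and can be equilibrated, C3a and C7a cannot, so C3a must be set absolutely and then direct C7a, C1 and C3. The hard part is the pair of adjacent quaternary carbons: C4 (ethyl, carboxyl) must be fixed relative to C3a while it is still exocyclic, and C5 (ethyl, styryl) relative to C4, and neither can be corrected afterwards. The carboxyl group on C4 is flanked by fully substituted carbons, so it has to travel as an ester that is removed by attack at the alkyl group, not at the carbonyl. Two styrene units and a trisubstituted ring alkene exclude hydrogenation, hydroboration and ozonolysis late in the route, an isopropenyl group next to a free acid would lactonise under protic acid, and the α-centres of the ketone tolerate base only once they are in their thermodynamic arrangement. The feature that opens the structure is C5: it is bonded to two alkenyl carbons (the styryl Cα and ring carbon C6) while C7 carries a methyl group, so C6=C7 can be made by metathesis between an isopropenyl group on C7a and one of two identical styryl groups on C5, and C5 becomes stereogenic only in that ring closure.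

## Retrosynthesis

**28 from 27 (O–CH3).** The acid is traced to methyl ester **27**. The ester is kept to the end because a free acid would interfere with every enolate and organometallic step. Methyl is chosen because it survives all of them and can still be removed by iodide at carbon. The forward step only has to leave C1 and C3 alone, and both are already at equilibrium.

**27 from 26 (C6=C7, the key cut).** Opening the ring alkene gives **26**, an all-trans cyclopentanone carrying an isopropenyl group on C7a and a C4–C5 arm whose C5 bears two identical styryl groups. Compared with cutting C5–C6 or C3a–C4/C5–C6, this cut leaves a precursor with no stereocentre at C5 and no alkene geometry to control. The forward reaction must choose between two diastereotopic styryl groups; it has the fixed C4 centre and the trans ring fusion to work with.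

**26 from 25, 22 and 21 (C1–ethyl, C7a–isopropenyl, C1=C7a).** The second half of the cyclopentanone is removed in the order ethyl, isopropenyl (from Grignard reagent **23**), unsaturation, back to ketone **21**. Each forward step is substrate-controlled: the isopropenyl group enters anti to the large C3a substituent and the ethyl group anti to the isopropenyl group. This half is built last on purpose, so that the C7a side of C3a is still an unsubstituted methylene when C4 is made.

**21 from 18 and 19 (one aryl–alkenyl bond).** One styryl group is traced to a vinyl group and iodobenzene **19**. Making both styryl groups directly in the sigmatropic step would need a secondary, benzylic dienyl ester. Its carbinol centre would couple to the face of C4 through the chair transition state, and the ester would ionise and be deprotonated easily. With a vinyl and a styryl group in **18**, C5 is a stereocentre of no consequence, because arylation makes the two groups identical.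

**18 from 15 (C4–C5).** A [3,3] shift of the silyl ketene acetal of dienyl ester **15** creates both quaternary carbons in one step and is the only disconnection that forces bond formation at the central, fully substituted carbon of the dienyl unit. Because the allylic terminus is CH2–O, nothing in the allyl part influences the face of C4; that choice rests on C3a, whose neighbour C3 still carries its methyl group cis to the side chain at this stage.

**15 from 14 and 4; 4 from 3, from 1 and 2.** The ester C–O bond is cut to keto acid **14** and dienol **4**. The dienol comes from dienoate **3**, made by olefination of enone **1** with phosphonate **2**. The geometry of the new double bond in **3** does not matter.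

**14 from 13, 12 and 11 (C2 oxygen).** The ketone is traced through alcohol **12** to the ring alkene of **11**. Hydroboration places oxygen on C2 and hydrogen on C3 anti to the side chain, which leaves the methyl group cis to it. A benzyl ester is used because it can be removed without base, so the cis methyl group reaches **14** intact.

**11 from 8, from 6 and 7; 6 from 5 (C3a–C4).** A first Ireland–Claisen rearrangement of butanoate **8** forms C3a–C4 and transfers the carbinol configuration of **6** to C3a. **6** comes from enone **5** by enantioselective reduction and is acylated with **7**. This is the only point where absolute configuration is introduced by a reagent.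

## Roads not taken

**Alternative 1:** Cut C3a–C4 and C5–C6 together. 2,3-Diethylmaleic anhydride **A1** supplies C4=C5 with both ethyl groups and both carbonyl carbons, and adds under high pressure to the 2-ethoxydiene **A2** to give the tricyclic anhydride **A3**.
- Merits: the ring and both quaternary carbons form in one step, and the cis relation of the two ethyl groups follows from the dienophile geometry with certainty. In this respect it is better than the chosen plan, whose C4/C5 relation depends on a facial preference in step 10 and a group selection in step 15.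
- Weak points: a tetrasubstituted dienophile needs very high pressure; the diene face is controlled only by the remote C1 and C3 substituents; the two anhydride carbonyls, both neopentyl, must then be told apart (one stays, the other becomes the styryl group); and the enol ether has to be turned into the C7-methyl alkene with C7a set trans by a protonation.
- Comparison: the chosen plan has every ring stereocentre in place before closure and needs no differentiation of like groups afterwards, but its ring-forming step is less certain than a suprafacial cycloaddition.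

**Alternative 2:** Cut C5–C6 alone. A zerovalent palladium catalyst made from Pd(OAc)2 and a diphosphine inserts into the C–I bond of vinyl iodide **A4**, adds 6-exo to C5 of the trisubstituted alkene, and β-hydride elimination toward the benzylic carbon gives the E-styryl group of **A5**.
- Merits: C5 becomes quaternary and the styrene appears in the ring-forming step, no styrene is sacrificed, and the face of one alkene is chosen instead of one of two identical groups. That selection is at least as well defined as the one in step 15 and could be reinforced by a chiral ligand.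
- Weak points: C4 must still be made as an exocyclic quaternary stereocentre, now attached to a trisubstituted alkene of defined geometry, and the Z-iodoalkene on C7a needs its own stereocontrolled synthesis. The precursor is harder to reach than **26**.
- Comparison: the chosen plan gets both quaternary carbons from one sigmatropic step and simple building blocks, and accepts a less conventional selection in return.

**Alternative 3:** Cut C1–C7a. Rh2(OAc)4 turns the α-diazo-β-keto ester **A6** into a carbenoid that inserts into the equatorial allylic C7a–H bond to give the trans-fused β-keto ester **A7**; alkylation and dealkoxycarbonylation would then place the C1 ethyl group.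
- Merits: five-membered C–H insertion is dependable and its trans selectivity is predictable, so as a ring closure it is more reliable than the metathesis of **26**.
- Weak points: it does nothing for the difficult part. The cyclohexene with C3a, C4 and C5 must already exist, the carbenoid can cyclopropanate the neighbouring ring alkene or the styrene, and three more steps follow the key step.
- Comparison: the chosen plan uses the cyclopentanone from the start as the template that directs C4, C7a and C1, and closes the six-membered ring last.

Key step: step 15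

Assumption: compounds 10–15 are carried as mixtures of epimers at the side-chain carbon that becomes C4, and 17 and 18 as mixtures at C5; step 10 erases the first centre and step 11 converges the second, so their SMILES leave these centres open.

## Steps

Step 1
Reactants: 1 (E)-1-phenylpent-1-en-3-one; 2 triethyl phosphonoacetate
Product: 3 ethyl (2E,4E)-3-ethyl-5-phenylpenta-2,4-dienoate
Conditions: NaH, THF, 0 °C → reflux
Reagents that add atoms: none
Why: Horner–Wadsworth–Emmons olefination of a conjugated ketone, as in the ionone to ionylideneacetate homologation; the 2E isomer should predominate, and the geometry of this bond is of no consequence because the carbon it ends on (C5) is converged in step 11.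

Step 2
Reactants: 3 ethyl (2E,4E)-3-ethyl-5-phenylpenta-2,4-dienoate
Product: 4 (2E,4E)-3-ethyl-5-phenylpenta-2,4-dien-1-ol
Conditions: i-Bu2AlH, CH2Cl2, −78 °C; aq. KNaC4H4O6 work-up
Reagents that add atoms: none
Why: 1,2-reduction of a conjugated ester to the allylic alcohol with i-Bu2AlH; the diene is not touched at low temperature.

Step 3
Reactants: 5 2-methylcyclopent-2-en-1-one
Product: 6 (1S)-2-methylcyclopent-2-en-1-ol
Conditions: (R)-2-methyl-CBS-oxazaborolidine (10 mol%), BH3·SMe2, THF, −20 °C; MeOH quench
Reagents that add atoms: none
Why: Corey–Bakshi–Shibata reduction; the methyl-bearing alkene arm acts as the large group, so the (R)-oxazaborolidine should deliver hydride to the face that gives the S carbinol, the one stereocentre the route takes from a reagent.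

Step 4
Reactants: 6 (1S)-2-methylcyclopent-2-en-1-ol; 7 butanoyl chloride
Product: 8 (1S)-2-methylcyclopent-2-en-1-yl butanoate
Conditions: pyridine, DMAP (cat.), CH2Cl2, 0 °C
Reagents that add atoms: none
Why: acylation of a secondary allylic alcohol by an acid chloride under nucleophilic catalysis; the carbinol centre is not involved.

Step 5
Reactants: 8 (1S)-2-methylcyclopent-2-en-1-yl butanoate
Product: 11 benzyl 2-[(1S)-2-methylcyclopent-2-en-1-yl]butanoate, via silyl ketene acetal 9 (not isolated), via trimethylsilyl ester 10 (not isolated)
Conditions: LiN(i-Pr)2, THF, −78 °C; Me3SiCl, −78 → 65 °C; then Bu4NF, BnBr, 25 °C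
Reagents that add atoms: benzyl bromide, BrCc1ccccc1
Why: Ireland–Claisen rearrangement; the suprafacial [3,3] shift forms C3a–C4 on the ring face from which the oxygen leaves, so the S carbinol should be transferred faithfully to C3a, while the side-chain centre forms as a mixture that does not matter. The carboxylate freed by fluoride is benzylated in the same flask.

Step 6
Reactants: 11 benzyl 2-[(1S)-2-methylcyclopent-2-en-1-yl]butanoate
Product: 12 benzyl 2-[(1R,2R,3R)-3-hydroxy-2-methylcyclopentyl]butanoate
Conditions: BH3·THF, THF, 0 °C; then NaOH, H2O2, 0 °C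
Reagents that add atoms: hydrogen peroxide, OO
Why: hydroboration–oxidation; borane adds anti to the C3a side chain with boron on the less substituted C2, so hydrogen arrives on C3 trans to the side chain, the methyl group is left cis to it, and the hydroxyl sits on C2 where the ketone is needed.

Step 7
Reactants: 12 benzyl 2-[(1R,2R,3R)-3-hydroxy-2-methylcyclopentyl]butanoate
Product: 13 benzyl 2-[(1R,2R)-2-methyl-3-oxocyclopentyl]butanoate
Conditions: Dess–Martin periodinane, NaHCO3, CH2Cl2, 0 → 25 °C
Reagents that add atoms: none
Why: Dess–Martin oxidation of a secondary alcohol; the buffered, non-basic medium should leave the cis methyl group on C3 in place.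

Step 8
Reactants: 13 benzyl 2-[(1R,2R)-2-methyl-3-oxocyclopentyl]butanoate
Product: 14 2-[(1R,2R)-2-methyl-3-oxocyclopentyl]butanoic acid
Conditions: H2 (1 atm), Pd/C, EtOAc, 25 °C
Reagents that add atoms: none
Why: hydrogenolysis of a benzyl ester; the acid is freed under neutral conditions, so neither the ketone nor the epimerisable C3 centre is disturbed.

Step 9
Reactants: 14 2-[(1R,2R)-2-methyl-3-oxocyclopentyl]butanoic acid; 4 (2E,4E)-3-ethyl-5-phenylpenta-2,4-dien-1-ol
Product: 15 (2E,4E)-3-ethyl-5-phenylpenta-2,4-dien-1-yl 2-[(1R,2R)-2-methyl-3-oxocyclopentyl]butanoate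
Conditions: DCC, DMAP (cat.), CH2Cl2, 0 → 25 °C
Reagents that add atoms: none
Why: Steglich esterification of an α-branched acid with a primary allylic alcohol; the primary C–O bond, unlike a benzylic dienyl one, should not ionise on handling.

Step 10
Reactants: 15 (2E,4E)-3-ethyl-5-phenylpenta-2,4-dien-1-yl 2-[(1R,2R)-2-methyl-3-oxocyclopentyl]butanoate
Product: 18 methyl (2R,4E)-3-ethenyl-2,3-diethyl-2-[(1R,2R)-2-methyl-3-oxocyclopentyl]-5-phenylpent-4-enoate, via bis-silylated ketene acetal 16 (not isolated), via keto acid 17 (not isolated)
Conditions: LiN(i-Pr)2 (2.5 equiv), Me3SiCl, Et3N, THF, −78 → 65 °C; then MeOH; then Me3SiCHN2, 0 °C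
Reagents that add atoms: (trimethylsilyl)diazomethane, C[Si](C)(C)C=[N+]=[N-]
Why: Ireland–Claisen rearrangement of an α,α-disubstituted ester, with the ketone masked in the flask as its kinetic C1 silyl enol ether; the [3,3] shift joins C4 to C5 and makes both quaternary carbons. Because the allylic terminus is CH2–O, the face of C4 is chosen by C3a alone, whatever the ketene acetal geometry: with C3a–H eclipsing the ketene acetal (allylic strain), C3 and its cis methyl group shield one face and C5 is delivered over the C7a methylene, which corresponds to the 4R centre. C5 forms as a mixture that step 11 converges.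

Step 11
Reactants: 18 methyl (2R,4E)-3-ethenyl-2,3-diethyl-2-[(1R,2R)-2-methyl-3-oxocyclopentyl]-5-phenylpent-4-enoate; 19 iodobenzene
Product: 21 methyl (2R,4E)-2,3-diethyl-2-[(1R,2S)-2-methyl-3-oxocyclopentyl]-5-phenyl-3-[(E)-2-phenylethenyl]pent-4-enoate, via cis-methyl bis-styryl ester 20 (not isolated)
Conditions: Pd(OAc)2 (5 mol%), Bu4NCl, K2CO3, DMF, 80 °C; then DBU, 25 °C
Reagents that add atoms: none
Why: Mizoroki–Heck arylation of the terminal vinyl group under ligand-free Jeffery conditions; β-hydride elimination can only occur away from quaternary C5, so the E-styrene forms and the two alkenyl groups on C5 become identical. The base then equilibrates C3 to the trans methyl arrangement.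

Step 12
Reactants: 21 methyl (2R,4E)-2,3-diethyl-2-[(1R,2S)-2-methyl-3-oxocyclopentyl]-5-phenyl-3-[(E)-2-phenylethenyl]pent-4-enoate
Product: 22 methyl (2R,4E)-2,3-diethyl-2-[(1R,5S)-5-methyl-4-oxocyclopent-2-en-1-yl]-5-phenyl-3-[(E)-2-phenylethenyl]pent-4-enoate
Conditions: LiN(i-Pr)2, THF, −78 °C; then PhS(Cl)=N-t-Bu, −78 °C
Reagents that add atoms: none
Why: Mukaiyama dehydrogenation; the kinetic enolate forms at the C1 methylene (C3 is a hindered methine and the ester has no α-hydrogen), is sulfinimidoylated and eliminates to the C1=C7a enone.

Step 13
Reactants: 22 methyl (2R,4E)-2,3-diethyl-2-[(1R,5S)-5-methyl-4-oxocyclopent-2-en-1-yl]-5-phenyl-3-[(E)-2-phenylethenyl]pent-4-enoate; 23 prop-1-en-2-ylmagnesium bromide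
Product: 25 methyl (2R,4E)-2,3-diethyl-2-[(1R,2S,5S)-2-methyl-3-oxo-5-(prop-1-en-2-yl)cyclopentyl]-5-phenyl-3-[(E)-2-phenylethenyl]pent-4-enoate, via trimethylsilyl enol ether 24 (not isolated)
Conditions: CuBr·SMe2 (20 mol%), Me3SiCl, THF, −78 → −30 °C; then 1 M HCl
Reagents that add atoms: none
Why: copper-catalysed conjugate addition of a Grignard reagent accelerated by Me3SiCl; on a 4-substituted cyclopentenone the nucleophile enters anti to the C3a substituent, which sets C7a trans.

Step 14
Reactants: 25 methyl (2R,4E)-2,3-diethyl-2-[(1R,2S,5S)-2-methyl-3-oxo-5-(prop-1-en-2-yl)cyclopentyl]-5-phenyl-3-[(E)-2-phenylethenyl]pent-4-enoate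
Product: 26 methyl (2R,4E)-2,3-diethyl-2-[(1R,2R,3S,5S)-3-ethyl-5-methyl-4-oxo-2-(prop-1-en-2-yl)cyclopentyl]-5-phenyl-3-[(E)-2-phenylethenyl]pent-4-enoate
Conditions: LiN(i-Pr)2, THF, −78 °C; then EtI, DMPU, −78 → −20 °C
Reagents that add atoms: iodoethane, CCI
Why: alkylation of the kinetic ketone enolate, formed at the C1 methylene and not at the C3 methine; iodoethane approaches anti to the neighbouring isopropenyl group, giving the trans arrangement that is also the thermodynamic one.

Step 15
Reactants: 26 methyl (2R,4E)-2,3-diethyl-2-[(1R,2R,3S,5S)-3-ethyl-5-methyl-4-oxo-2-(prop-1-en-2-yl)cyclopentyl]-5-phenyl-3-[(E)-2-phenylethenyl]pent-4-enoate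
Product: 27 methyl (1S,3S,3aR,4R,5S,7aR)-1,4,5-triethyl-3,7-dimethyl-2-oxo-5-[(E)-2-phenylethenyl]-2,3,3a,4,5,7a-hexahydro-1H-indene-4-carboxylate
Conditions: RuCl2(=CHPh)(PCy3)(H2IMes) (second-generation Grubbs catalyst, 10 mol%), toluene, 0.005 M, 80 °C
Reagents that add atoms: none
Why: Ring-closing metathesis: the ruthenium benzylidene exchanges onto one styryl group to give a Ru=CH–C5 alkylidene, which adds across the isopropenyl double bond to a ruthenacyclobutane; cycloreversion closes the ring at the trisubstituted C6=C7 alkene, and the Ru=CH2 left behind takes up the next styryl group with release of styrene. The closest known reaction type is the diastereoselective ring-closing metathesis of prochiral substrates that carry two identical alkenyl groups on one carbon. The six-membered ring closes between arms that are trans on the cyclopentanone, so only one half-chair is open to it, with C3a–H and C7a–H axial and, because C4 is already fixed, the C4 ethyl group axial and the ester equatorial. C5 becomes stereogenic here and is controlled by the substrate: in the favoured closure the remaining styryl group is pseudoaxial, anti to the axial C4 ethyl group and syn only to C3a–H, while the C5 ethyl group is pseudoequatorial. The other closure would put the C5 ethyl group pseudoaxial and place the long styryl group pseudoequatorially, beside the ruthenium-bearing C6 and gauche to both C4 substituents. Loading onto either styryl group is reversible through exchange with the styrene set free, so the choice is made in the ring-closing transition state; this is why the reaction is run warm and dilute. No other selectivity is needed, since the ketone and ester are spectators and two styryl groups on one carbon cannot close a ring with each other.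

Step 16
Reactants: 27 methyl (1S,3S,3aR,4R,5S,7aR)-1,4,5-triethyl-3,7-dimethyl-2-oxo-5-[(E)-2-phenylethenyl]-2,3,3a,4,5,7a-hexahydro-1H-indene-4-carboxylate
Product: 28 (1S,3S,3aR,4R,5S,7aR)-1,4,5-triethyl-3,7-dimethyl-2-oxo-5-[(E)-2-phenylethenyl]-2,3,3a,4,5,7a-hexahydro-1H-indene-4-carboxylic acid
Conditions: LiI, pyridine, reflux; then 1 M HCl
Reagents that add atoms: none
Why: nucleophilic dealkylation of a hindered methyl ester (SN2 attack of iodide at the methyl carbon), which avoids the shielded carbonyl; C1 and C3 are already in their thermodynamic trans arrangement, so the hot basic medium should not change them.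

## Compound list

1 | (E)-1-phenylpent-1-en-3-one | CCC(=O)/C=C/c1ccccc1 | starting material
2 | triethyl phosphonoacetate | CCOC(=O)CP(=O)(OCC)OCC | starting material
3 | ethyl (2E,4E)-3-ethyl-5-phenylpenta-2,4-dienoate | CCOC(=O)/C=C(CC)/C=C/c1ccccc1 | intermediate
4 | (2E,4E)-3-ethyl-5-phenylpenta-2,4-dien-1-ol | OC/C=C(CC)/C=C/c1ccccc1 | intermediate
5 | 2-methylcyclopent-2-en-1-one | CC1=CCCC1=O | starting material
6 | (1S)-2-methylcyclopent-2-en-1-ol | O[C@H]1CCC=C1C | intermediate
7 | butanoyl chloride | CCCC(Cl)=O | starting material
8 | (1S)-2-methylcyclopent-2-en-1-yl butanoate | CCCC(=O)O[C@H]1CCC=C1C | intermediate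
9 | (E)-trimethylsilyl ketene acetal of 8 (ethyl trans to OSiMe3) | CC/C=C(/O[Si](C)(C)C)O[C@H]1CCC=C1C | intermediate
10 | trimethylsilyl 2-[(1S)-2-methylcyclopent-2-en-1-yl]butanoate (both epimers at chain C2) | CCC(C(=O)O[Si](C)(C)C)[C@@H]1CCC=C1C | intermediate
11 | benzyl 2-[(1S)-2-methylcyclopent-2-en-1-yl]butanoate (both epimers at chain C2) | CCC(C(=O)OCc1ccccc1)[C@@H]1CCC=C1C | intermediate
12 | benzyl 2-[(1R,2R,3R)-3-hydroxy-2-methylcyclopentyl]butanoate (methyl cis to side chain, hydroxyl trans to both) | CCC(C(=O)OCc1ccccc1)[C@@H]1CC[C@@H](O)[C@@H]1C | intermediate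
13 | benzyl 2-[(1R,2R)-2-methyl-3-oxocyclopentyl]butanoate (methyl cis to side chain) | CCC(C(=O)OCc1ccccc1)[C@@H]1CCC(=O)[C@@H]1C | intermediate
14 | 2-[(1R,2R)-2-methyl-3-oxocyclopentyl]butanoic acid | CCC(C(=O)O)[C@@H]1CCC(=O)[C@@H]1C | intermediate
15 | (2E,4E)-3-ethyl-5-phenylpenta-2,4-dien-1-yl 2-[(1R,2R)-2-methyl-3-oxocyclopentyl]butanoate | CCC(C(=O)OC/C=C(CC)/C=C/c1ccccc1)[C@@H]1CCC(=O)[C@@H]1C | intermediate
16 | bis(trimethylsilyl) derivative of 15 (ketene acetal at C4, enol ether C2=C1; ketene acetal geometry open) | CCC(=C(O[Si](C)(C)C)OC/C=C(CC)/C=C/c1ccccc1)[C@@H]1CC=C(O[Si](C)(C)C)[C@@H]1C | intermediate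
17 | (2R,4E)-3-ethenyl-2,3-diethyl-2-[(1R,2R)-2-methyl-3-oxocyclopentyl]-5-phenylpent-4-enoic acid (both epimers at chain C3) | C[C@H]1C(=O)CC[C@H]1[C@@](CC)(C(=O)O)C(CC)(C=C)/C=C/c1ccccc1 | intermediate
18 | methyl (2R,4E)-3-ethenyl-2,3-diethyl-2-[(1R,2R)-2-methyl-3-oxocyclopentyl]-5-phenylpent-4-enoate (both epimers at chain C3) | C[C@H]1C(=O)CC[C@H]1[C@@](CC)(C(=O)OC)C(CC)(C=C)/C=C/c1ccccc1 | intermediate
19 | iodobenzene | Ic1ccccc1 | starting material
20 | methyl (2R,4E)-2,3-diethyl-2-[(1R,2R)-2-methyl-3-oxocyclopentyl]-5-phenyl-3-[(E)-2-phenylethenyl]pent-4-enoate (ring methyl cis) | C[C@H]1C(=O)CC[C@H]1[C@@](CC)(C(=O)OC)C(CC)(/C=C/c1ccccc1)/C=C/c1ccccc1 | intermediate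
21 | methyl (2R,4E)-2,3-diethyl-2-[(1R,2S)-2-methyl-3-oxocyclopentyl]-5-phenyl-3-[(E)-2-phenylethenyl]pent-4-enoate (ring methyl trans) | C[C@@H]1C(=O)CC[C@H]1[C@@](CC)(C(=O)OC)C(CC)(/C=C/c1ccccc1)/C=C/c1ccccc1 | intermediate
22 | methyl (2R,4E)-2,3-diethyl-2-[(1R,5S)-5-methyl-4-oxocyclopent-2-en-1-yl]-5-phenyl-3-[(E)-2-phenylethenyl]pent-4-enoate | C[C@@H]1C(=O)C=C[C@H]1[C@@](CC)(C(=O)OC)C(CC)(/C=C/c1ccccc1)/C=C/c1ccccc1 | intermediate
23 | prop-1-en-2-ylmagnesium bromide | CC(=C)[Mg]Br | starting material
24 | trimethylsilyl enol ether (C2=C1) of 25 | C[C@@H]1C(O[Si](C)(C)C)=C[C@H](C(C)=C)[C@H]1[C@@](CC)(C(=O)OC)C(CC)(/C=C/c1ccccc1)/C=C/c1ccccc1 | intermediate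
25 | methyl (2R,4E)-2,3-diethyl-2-[(1R,2S,5S)-2-methyl-3-oxo-5-(prop-1-en-2-yl)cyclopentyl]-5-phenyl-3-[(E)-2-phenylethenyl]pent-4-enoate | C[C@@H]1C(=O)C[C@H](C(C)=C)[C@H]1[C@@](CC)(C(=O)OC)C(CC)(/C=C/c1ccccc1)/C=C/c1ccccc1 | intermediate
26 | methyl (2R,4E)-2,3-diethyl-2-[(1R,2R,3S,5S)-3-ethyl-5-methyl-4-oxo-2-(prop-1-en-2-yl)cyclopentyl]-5-phenyl-3-[(E)-2-phenylethenyl]pent-4-enoate | CC[C@@H]1C(=O)[C@@H](C)[C@H]([C@@](CC)(C(=O)OC)C(CC)(/C=C/c2ccccc2)/C=C/c2ccccc2)[C@H]1C(C)=C | intermediate
27 | methyl (1S,3S,3aR,4R,5S,7aR)-1,4,5-triethyl-3,7-dimethyl-2-oxo-5-[(E)-2-phenylethenyl]-2,3,3a,4,5,7a-hexahydro-1H-indene-4-carboxylate | CC[C@@H]1C(=O)[C@@H](C)[C@H]2[C@H]1C(C)=C[C@@](/C=C/c1ccccc1)(CC)[C@]2(CC)C(=O)OC | intermediate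
28 | (1S,3S,3aR,4R,5S,7aR)-1,4,5-triethyl-3,7-dimethyl-2-oxo-5-[(E)-2-phenylethenyl]-2,3,3a,4,5,7a-hexahydro-1H-indene-4-carboxylic acid | CC[C@@H]1C(=O)[C@@H](C)[C@H]2[C@H]1C(C)=C[C@@](/C=C/c1ccccc1)(CC)[C@]2(CC)C(=O)O | target

## Step count and least certain steps

Total: 16 steps. Longest linear sequence: 14 steps (steps 3–16, from 5); the two-step dienol branch (steps 1–2) joins at step 9.

**Step 15 (key step).** The most likely failure is weak discrimination between the two diastereotopic styryl groups, since the two closures differ only by exchanging an ethyl and a styryl group between pseudoaxial and pseudoequatorial sites; slow closure at a neopentyl alkylidene could also let intermolecular metathesis compete. The fallback gives C5 its configuration before the ring is closed. It sets out from 18: the two C5 epimers of 18 are separated by chromatography, and the (3R) epimer is epimerised at the ring methyl group with DBU to the trans-methyl vinyl ketone F1; the other epimer goes through step 11 as before. Dehydrogenation as in step 12 gives the cyclopentenone F2, conjugate addition as in step 13 the isopropenyl ketone F3, and ethylation as in step 14 the vinyl triene F4. Ring-closing metathesis of F4 with RuCl2(=CHPh)(PCy3)(H2IMes) joins the isopropenyl group to the terminal vinyl group, which reacts much more readily than the styryl group, with loss of ethene, and the route is rejoined at 27.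

**Step 10.** The most likely failure is poor face selection at C4, through partial epimerisation of the cis methyl group while 13–15 are handled or through enolisation toward C3. Competing deprotonation at the dienylic O–CH2 group and a slow rearrangement between two fully substituted termini are further risks. The fallback locks the directing methyl group by keeping C2 at the alcohol level. It sets out from 12: silylation (t-BuMe2SiCl, imidazole) gives the silyl ether F5, hydrogenolysis the silyloxy acid F6, and esterification with 4 the silyloxy dienyl ester F7. Ireland–Claisen rearrangement and methylation as in step 10, now with one equivalent of base, give the silyloxy vinyl ester F8; Heck arylation as in step 11 gives the bis-styryl silyl ether F9; Bu4NF gives the alcohol F10. Dess–Martin oxidation of F10 followed by DBU returns the route at 21.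

**Step 14.** The most likely failure is proton exchange between product and enolate during a slow alkylation with iodoethane, leading to over-alkylation and recovered ketone. The fallback replaces alkylation by an aldol sequence. It sets out from 25: the same kinetic enolate is added to acetaldehyde to give the aldol F11, dehydration (MeSO2Cl, Et3N, then DBU) gives the ethylidene ketone F12, and conjugate reduction of F12 with [(Ph3P)CuH]6 followed by base equilibration returns the route at 26.

**Step 13.** The most likely failure is sluggish or 1,2-addition, because the β-carbon lies next to the very large C3a substituent. The fallback is a rhodium-catalysed conjugate addition of the boronic ester 4,4,5,5-tetramethyl-2-(prop-1-en-2-yl)-1,3,2-dioxaborolane ([Rh(cod)Cl]2, KOH, dioxane–water), which sets out from 22 and comes back at 25 without any new compound.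

**Step 11.** The most likely failure is slow insertion at the neopentyl vinyl group, with catalyst decomposition before conversion is complete. The fallback is cross-metathesis of 18 with excess styrene using RuCl2(=CH-C6H4-2-O-i-Pr)(H2IMes), the second-generation Hoveyda–Grubbs catalyst; it sets out from 18, gives 20 and, after DBU, comes back at 21 without any new compound.

## Further compounds

F1 | step 15 | methyl (2R,3R,4E)-3-ethenyl-2,3-diethyl-2-[(1R,2S)-2-methyl-3-oxocyclopentyl]-5-phenylpent-4-enoate | C[C@@H]1C(=O)CC[C@H]1[C@@](CC)(C(=O)OC)[C@](CC)(C=C)/C=C/c1ccccc1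
F2 | step 15 | methyl (2R,3R,4E)-3-ethenyl-2,3-diethyl-2-[(1R,5S)-5-methyl-4-oxocyclopent-2-en-1-yl]-5-phenylpent-4-enoate | C[C@@H]1C(=O)C=C[C@H]1[C@@](CC)(C(=O)OC)[C@](CC)(C=C)/C=C/c1ccccc1
F3 | step 15 | methyl (2R,3R,4E)-3-ethenyl-2,3-diethyl-2-[(1R,2S,5S)-2-methyl-3-oxo-5-(prop-1-en-2-yl)cyclopentyl]-5-phenylpent-4-enoate | C[C@@H]1C(=O)C[C@H](C(C)=C)[C@H]1[C@@](CC)(C(=O)OC)[C@](CC)(C=C)/C=C/c1ccccc1
F4 | step 15 | methyl (2R,3R,4E)-3-ethenyl-2,3-diethyl-2-[(1R,2R,3S,5S)-3-ethyl-5-methyl-4-oxo-2-(prop-1-en-2-yl)cyclopentyl]-5-phenylpent-4-enoate | CC[C@@H]1C(=O)[C@@H](C)[C@H]([C@@](CC)(C(=O)OC)[C@](CC)(C=C)/C=C/c2ccccc2)[C@H]1C(C)=C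
F5 | step 10 | benzyl 2-[(1R,2R,3R)-3-(tert-butyldimethylsilyloxy)-2-methylcyclopentyl]butanoate | CCC(C(=O)OCc1ccccc1)[C@@H]1CC[C@@H](O[Si](C)(C)C(C)(C)C)[C@@H]1C
F6 | step 10 | 2-[(1R,2R,3R)-3-(tert-butyldimethylsilyloxy)-2-methylcyclopentyl]butanoic acid | CCC(C(=O)O)[C@@H]1CC[C@@H](O[Si](C)(C)C(C)(C)C)[C@@H]1C
F7 | step 10 | (2E,4E)-3-ethyl-5-phenylpenta-2,4-dien-1-yl 2-[(1R,2R,3R)-3-(tert-butyldimethylsilyloxy)-2-methylcyclopentyl]butanoate | CCC(C(=O)OC/C=C(CC)/C=C/c1ccccc1)[C@@H]1CC[C@@H](O[Si](C)(C)C(C)(C)C)[C@@H]1C
F8 | step 10 | methyl (2R,4E)-2-[(1R,2R,3R)-3-(tert-butyldimethylsilyloxy)-2-methylcyclopentyl]-3-ethenyl-2,3-diethyl-5-phenylpent-4-enoate (both epimers at chain C3) | C[C@H]1[C@H](O[Si](C)(C)C(C)(C)C)CC[C@H]1[C@@](CC)(C(=O)OC)C(CC)(C=C)/C=C/c1ccccc1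
F9 | step 10 | methyl (2R,4E)-2-[(1R,2R,3R)-3-(tert-butyldimethylsilyloxy)-2-methylcyclopentyl]-2,3-diethyl-5-phenyl-3-[(E)-2-phenylethenyl]pent-4-enoate | C[C@H]1[C@H](O[Si](C)(C)C(C)(C)C)CC[C@H]1[C@@](CC)(C(=O)OC)C(CC)(/C=C/c1ccccc1)/C=C/c1ccccc1
F10 | step 10 | methyl (2R,4E)-2,3-diethyl-2-[(1R,2R,3R)-3-hydroxy-2-methylcyclopentyl]-5-phenyl-3-[(E)-2-phenylethenyl]pent-4-enoate | C[C@H]1[C@H](O)CC[C@H]1[C@@](CC)(C(=O)OC)C(CC)(/C=C/c1ccccc1)/C=C/c1ccccc1
F11 | step 14 | aldol of 25 with acetaldehyde: 1-hydroxyethyl group on C1, trans to the isopropenyl group (carbinol centre open) | C[C@@H]1C(=O)[C@@H](C(C)O)[C@H](C(C)=C)[C@H]1[C@@](CC)(C(=O)OC)C(CC)(/C=C/c1ccccc1)/C=C/c1ccccc1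
F12 | step 14 | (E)-ethylidene ketone from F11 (exocyclic C1=CH–CH3) | C[C@@H]1C(=O)/C(=C/C)[C@H](C(C)=C)[C@H]1[C@@](CC)(C(=O)OC)C(CC)(/C=C/c1ccccc1)/C=C/c1ccccc1
F0 | step 13 | none | none
F0 | step 11 | none | none
A1 | alternative 1 | 2,3-diethylmaleic anhydride | CCC1=C(CC)C(=O)OC1=O
A2 | alternative 1 | 2-ethoxydiene: C2-dioxolane cyclopentene with C3a=C7a and a 1-ethoxyethenyl group on C7a | CC[C@@H]1C2(OCCO2)[C@@H](C)C=C1C(OCC)=C
A3 | alternative 1 | tricyclic anhydride adduct (enol ether C7=C7a) | CC[C@@H]1C2(OCCO2)[C@@H](C)[C@H]3C1=C(OCC)C[C@]4(CC)C(=O)OC(=O)[C@]34CC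
A4 | alternative 2 | Heck precursor: (Z)-iodoalkene on C7a and trisubstituted C5=Cα alkene bearing a benzyl group | CC[C@@H]1C2(OCCO2)[C@@H](C)[C@H]([C@@](CC)(C(=O)OC)/C(CC)=C/Cc2ccccc2)[C@H]1/C(C)=C\I
A5 | alternative 2 | C2-dioxolane methyl ester of the target | CC[C@@H]1C2(OCCO2)[C@@H](C)[C@H]3[C@H]1C(C)=C[C@@](/C=C/c1ccccc1)(CC)[C@]3(CC)C(=O)OC
A6 | alternative 3 | α-diazo-β-keto ester attached through C3 to C3a of the cyclohexene | COC(=O)C(=[N+]=[N-])C(=O)[C@@H](C)[C@H]1CC(C)=C[C@@](/C=C/c2ccccc2)(CC)[C@]1(CC)C(=O)OC
A7 | alternative 3 | trans-fused β-keto ester (CO2Me on C1) | COC(=O)[C@@H]1C(=O)[C@@H](C)[C@H]2[C@H]1C(C)=C[C@@](/C=C/c1ccccc1)(CC)[C@]2(CC)C(=O)OC
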